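## Plan

1. Numbering runs from C1 (carboxyl carbon) to C15 (benzylic CH2). The ring atoms are C3, C4, C5, O1 (bonded to C5) and O2 (bonded to C3). The enabling feature is the 1,2-dioxolane itself. Its two oxygen-bearing carbons C3 and C5 are both quaternary and are bridged by the C4 methylene. C5–O1–O2 is therefore a methyl ketone at the peroxide oxidation level (a peroxycarbenium ion), and C3–C4 is the C=C bond of a 2-substituted propene whose inner carbon can carry a tertiary cation.
2. Cuts, in retrosynthetic order: the C1 acid goes back to a silyl-protected primary alcohol. C4–C5 and C3–O2 are cut together, opening the ring to a silylperoxy ketal plus an alkene. The C5 peroxy ketal goes back to a C5=CH2 alkene (ozonolysis in methanol). Then C8–C9 (alkyl–alkyl coupling), C14–C15 (Wittig) and C6–C7 (enolate alkylation) are cut.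
3. Forward: the C9–C15 phenylalkyl bromide and the C5–C8 tosylate, which already carries the isopropenyl end, take three steps each and are then joined. The chain end becomes the silylperoxy ketal, the only ring closes in the annulation, and C1 is raised to the acid last.
4. Stereochemistry: C11 is bought with (S)-citronellyl bromide, and C7 is set by an Evans alkylation with the (R)-benzyl auxiliary. C3 and C5 arise in the annulation. Their cis relationship comes from the closure geometry, but C7 influences the absolute sense at C5 only weakly, so separation of diastereomers is part of the plan.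

Key step: step 11

Assumption: the C3/C5 isomers formed in the ring-forming step are true diastereomers, because C7 and C11 are fixed, and are taken to be separable by chromatography.

## Route

Step 1
Reactants: 1 (S)-citronellyl bromide [(6S)-8-bromo-2,6-dimethyloct-2-ene]
Product: 3 (4S)-6-bromo-4-methylhexanal, via secondary ozonide 2 (not isolated)
Conditions: O3, CH2Cl2, −78 °C; PPh3, −78 °C to rt
Reagents that add atoms: ozone, [O-][O+]=O
Why: Criegee ozonolysis of the only C=C bond, followed by phosphine reduction of the ozonide, removes the isopropylidene carbon as acetone and leaves the primary bromide and the remote C11 stereocentre untouched.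

Step 2
Reactants: 3 (4S)-6-bromo-4-methylhexanal; 4 benzyltriphenylphosphonium chloride
Product: 6 [(5S)-7-bromo-5-methylhept-1-en-1-yl]benzene (E/Z mixture), via benzylidene ylide 5 (not isolated)
Conditions: 4, KOt-Bu (slightly less than 4), THF, 0 °C; then 3, −78 °C to rt
Reagents that add atoms: none
Why: Wittig olefination with the semistabilised benzylide should be far faster at the aldehyde than alkylation or elimination at the primary bromide, and the alkene geometry does not matter because the double bond is saturated next.

Step 3
Reactants: 6 [(5S)-7-bromo-5-methylhept-1-en-1-yl]benzene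
Product: 7 [(5S)-7-bromo-5-methylheptyl]benzene
Conditions: H2 (1 atm), 10% Pd/C, EtOAc, rt
Reagents that add atoms: none
Why: Heterogeneous catalytic hydrogenation saturates the styrene-type double bond quickly under neutral conditions, which should not reduce an unactivated primary alkyl bromide or the arene.

Step 4
Reactants: 8 (4R)-4-benzyl-3-propanoyl-1,3-oxazolidin-2-one; 9 3-bromo-2-methylprop-1-ene (methallyl bromide)
Product: 11 (4R)-4-benzyl-3-[(2S)-2,4-dimethylpent-4-enoyl]-1,3-oxazolidin-2-one, via sodium (Z)-enolate 10 (not isolated)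
Conditions: NaHMDS, THF, −78 °C; 9, Bu4NI (cat.), −78 to −30 °C
Reagents that add atoms: none
Why: In this Evans asymmetric alkylation the chelated (Z)-enolate is attacked by the allylic bromide on the face away from the benzyl group of the (R)-auxiliary, which sets the future C7 centre (2S in the imide) and brings in C5, C6 and the C5 methyl group.

Step 5
Reactants: 11 (4R)-4-benzyl-3-[(2S)-2,4-dimethylpent-4-enoyl]-1,3-oxazolidin-2-one
Product: 12 (2S)-2,4-dimethylpent-4-en-1-ol
Conditions: LiBH4, H2O (1 equiv), Et2O, 0 °C
Reagents that add atoms: none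
Why: Reductive cleavage of the auxiliary with borohydride attacks the exocyclic imide carbonyl without enolisation, so the α-stereocentre is kept, the alkene is untouched and the oxazolidinone is recovered.

Step 6
Reactants: 12 (2S)-2,4-dimethylpent-4-en-1-ol
Product: 13 (2S)-2,4-dimethylpent-4-en-1-yl 4-methylbenzenesulfonate
Conditions: TsCl, Et3N, DMAP (cat.), CH2Cl2, 0 °C to rt
Reagents that add atoms: p-toluenesulfonyl chloride, Cc1ccc(cc1)S(=O)(=O)Cl
Why: O-sulfonylation of a primary alcohol breaks no bond at the stereocentre and turns the volatile alcohol into a non-volatile electrophile.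

Step 7
Reactants: 7 [(5S)-7-bromo-5-methylheptyl]benzene; 13 (2S)-2,4-dimethylpent-4-en-1-yl 4-methylbenzenesulfonate
Product: 15 [(5S,9R)-5,9,11-trimethyldodec-11-en-1-yl]benzene, via Grignard reagent 14 (not isolated)
Conditions: 7, Mg, THF, rt to 40 °C; then 13, Li2CuCl4 (5 mol %), THF, −78 °C to rt
Reagents that add atoms: none
Why: The Li2CuCl4-catalysed alkyl–alkyl cross-coupling of a primary Grignard reagent with a primary tosylate forms C8–C9 by displacement at a non-stereogenic carbon, so both methyl-bearing centres are carried over and the C7 descriptor changes from S to R only through CIP priorities.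

Step 8
Reactants: 15 [(5S,9R)-5,9,11-trimethyldodec-11-en-1-yl]benzene
Product: 17 [(5S,9R)-11-hydroperoxy-11-methoxy-5,9-dimethyldodecyl]benzene (both epimers at the ketal carbon C5 of the target numbering), via carbonyl oxide 16 (not isolated)
Conditions: O3, CH2Cl2–MeOH, −78 °C, dye end point; N2 purge, no reductant
Reagents that add atoms: ozone, [O-][O+]=O; methanol, CO
Why: In this Criegee ozonolysis in a participating solvent, the primary ozonide of a 1,1-disubstituted alkene should cleave mainly to the more substituted carbonyl oxide plus formaldehyde, methanol traps that carbonyl oxide as the α-methoxy hydroperoxide, and the much less reactive phenyl ring is spared by stopping at the end point.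

Step 9
Reactants: 17 [(5S,9R)-11-hydroperoxy-11-methoxy-5,9-dimethyldodecyl]benzene
Product: 18 triethyl{[(4R,8S)-2-methoxy-4,8-dimethyl-12-phenyldodecan-2-yl]peroxy}silane (both ketal epimers)
Conditions: Et3SiCl, imidazole, DMF, 0 °C
Reagents that add atoms: chlorotriethylsilane, CC[Si](Cl)(CC)CC
Why: O-silylation of the acidic hydroperoxide under imidazole catalysis is a standard protection that leaves the O–O bond and the ketal intact and installs the silyl group that is released in the ring closure.

Step 10
Reactants: 19 3-methylbut-3-en-1-ol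
Product: 20 tert-butyl[(3-methylbut-3-en-1-yl)oxy]diphenylsilane
Conditions: TBDPSCl, imidazole, CH2Cl2, rt
Reagents that add atoms: tert-butyl(chloro)diphenylsilane, CC(C)(C)[Si](Cl)(c1ccccc1)c1ccccc1
Why: Standard silyl ether formation masks the C1 hydroxyl as a bulky, weakly Lewis-basic and acid-robust ether that should tolerate tin(IV) chloride at low temperature.

Step 11
Reactants: 18 triethyl{[(4R,8S)-2-methoxy-4,8-dimethyl-12-phenyldodecan-2-yl]peroxy}silane; 20 tert-butyl[(3-methylbut-3-en-1-yl)oxy]diphenylsilane
Product: 23 tert-butyl(2-{(3S,5R)-5-[(2R,6S)-2,6-dimethyl-10-phenyldecyl]-3,5-dimethyl-1,2-dioxolan-3-yl}ethoxy)diphenylsilane (C2 and C6 arms cis; isolated from its diastereomers), via peroxycarbenium ion 21 (not isolated), via tertiary C3 cation 22 (not isolated)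
Conditions: 20 (2 equiv), SnCl4 (1 equiv, added last), CH2Cl2, −78 °C; aq NaHCO3
Reagents that add atoms: none
Why: SnCl4 binds the more basic methoxy oxygen of 18 and removes it, so both ketal epimers converge on the planar ion 21, whose C5 is attacked by the unhindered CH2 terminus of 20 to form C4–C5 and leave the charge on the dialkyl-substituted C3 of 22. Ring closure follows when O2, still carrying Et3Si, donates a lone pair to C3 and chloride strips the silyl group from the resulting oxonium ion; overall this is the known Lewis acid-promoted (3+2) annulation of triethylsilylperoxy ketals with 1,1-disubstituted alkenes. The single ring closes by five-membered attack of oxygen on a free tertiary carbocation, formally 5-endo with respect to the former C3=C4 bond but without a stereoelectronic penalty, since no π bond remains at the moment of closure. C3 is set relative to C5 in an envelope-like closure that keeps the two long arms pseudo-equatorial and hence cis (the C2 arm is enlarged by OTBDPS and the C6 arm is β-branched), whereas the face of 21 that is attacked, and so the absolute sense at C5, is steered only by the C7 methyl group in a 1,3-relationship and should be weakly biased. The step needs three selectivities: Markovnikov regiochemistry, secured by a tertiary rather than a primary cation; ionisation of C–OMe rather than C–OOSi, secured by the lower basicity and silyl shielding of the peroxide oxygens; and closure faster than proton loss or chloride capture, favoured by −78 °C, the labile Et3Si group and excess alkene present before the Lewis acid is added. Compound 23 is therefore expected together with the other cis isomer and the trans pair, and it is to be isolated by silica gel chromatography followed by HPLC.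

Step 12
Reactants: 23 tert-butyl(2-{(3S,5R)-5-[(2R,6S)-2,6-dimethyl-10-phenyldecyl]-3,5-dimethyl-1,2-dioxolan-3-yl}ethoxy)diphenylsilane
Product: 24 2-{(3S,5R)-5-[(2R,6S)-2,6-dimethyl-10-phenyldecyl]-3,5-dimethyl-1,2-dioxolan-3-yl}ethan-1-ol
Conditions: TBAF, AcOH, THF, 0 °C to rt
Reagents that add atoms: none
Why: Buffered fluoride-mediated desilylation is compatible with the peroxide because neither C3 nor C5 carries a hydrogen, so base-induced Kornblum–DeLaMare fragmentation is not possible.

Step 13
Reactants: 24 2-{(3S,5R)-5-[(2R,6S)-2,6-dimethyl-10-phenyldecyl]-3,5-dimethyl-1,2-dioxolan-3-yl}ethan-1-ol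
Product: 26 2-{(3R,5R)-5-[(2R,6S)-2,6-dimethyl-10-phenyldecyl]-3,5-dimethyl-1,2-dioxolan-3-yl}acetic acid (target), via dioxolane aldehyde 25 (not isolated)
Conditions: TEMPO (cat.), PhI(OAc)2 (2.2 equiv), MeCN–H2O, rt
Reagents that add atoms: water, O
Why: The TEMPO/PhI(OAc)2 oxoammonium oxidation takes the primary alcohol through the aldehyde hydrate to the acid in a mildly acidic, metal-free and non-reducing medium, which should leave the O–O bond, the benzylic position and the β-peroxy linkage intact; the C3 descriptor changes from S to R only through CIP priorities.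

## Compound list

1 | (S)-citronellyl bromide, (6S)-8-bromo-2,6-dimethyloct-2-ene | C[C@@H](CCC=C(C)C)CCBr | starting material
2 | 3-[(3S)-5-bromo-3-methylpentyl]-5,5-dimethyl-1,2,4-trioxolane (secondary ozonide, ring epimers) | C[C@@H](CCC1OOC(C)(C)O1)CCBr | intermediate
3 | (4S)-6-bromo-4-methylhexanal | C[C@@H](CCC=O)CCBr | intermediate
4 | benzyltriphenylphosphonium chloride | [Cl-].c1ccc(cc1)C[P+](c1ccccc1)(c1ccccc1)c1ccccc1 | starting material
5 | benzylidene(triphenyl)phosphorane | c1ccccc1C=P(c1ccccc1)(c1ccccc1)c1ccccc1 | intermediate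
6 | [(5S)-7-bromo-5-methylhept-1-en-1-yl]benzene (E/Z) | C[C@@H](CCC=Cc1ccccc1)CCBr | intermediate
7 | [(5S)-7-bromo-5-methylheptyl]benzene | C[C@@H](CCCCc1ccccc1)CCBr | intermediate
8 | (4R)-4-benzyl-3-propanoyl-1,3-oxazolidin-2-one | CCC(=O)N1[C@H](Cc2ccccc2)COC1=O | starting material
9 | 3-bromo-2-methylprop-1-ene | C=C(C)CBr | starting material
10 | sodium (Z)-enolate of 8 | C/C=C(\[O-])N1[C@H](Cc2ccccc2)COC1=O.[Na+] | intermediate
11 | (4R)-4-benzyl-3-[(2S)-2,4-dimethylpent-4-enoyl]-1,3-oxazolidin-2-one | C=C(C)C[C@H](C)C(=O)N1[C@H](Cc2ccccc2)COC1=O | intermediate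
12 | (2S)-2,4-dimethylpent-4-en-1-ol | C=C(C)C[C@H](C)CO | intermediate
13 | (2S)-2,4-dimethylpent-4-en-1-yl 4-methylbenzenesulfonate | C=C(C)C[C@H](C)COS(=O)(=O)c1ccc(C)cc1 | intermediate
14 | [(3S)-3-methyl-7-phenylheptyl]magnesium bromide | C[C@@H](CCCCc1ccccc1)CC[Mg]Br | intermediate
15 | [(5S,9R)-5,9,11-trimethyldodec-11-en-1-yl]benzene | C[C@@H](CCCCc1ccccc1)CCC[C@@H](C)CC(C)=C | intermediate
16 | carbonyl oxide at C5, (4R,8S)-4,8-dimethyl-12-phenyldodecan-2-one O-oxide | C[C@@H](CCCCc1ccccc1)CCC[C@@H](C)CC(C)=[O+][O-] | intermediate
17 | [(5S,9R)-11-hydroperoxy-11-methoxy-5,9-dimethyldodecyl]benzene (ketal epimers) | C[C@@H](CCCCc1ccccc1)CCC[C@@H](C)CC(C)(OC)OO | intermediate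
18 | triethyl{[(4R,8S)-2-methoxy-4,8-dimethyl-12-phenyldodecan-2-yl]peroxy}silane (ketal epimers) | C[C@@H](CCCCc1ccccc1)CCC[C@@H](C)CC(C)(OC)OO[Si](CC)(CC)CC | intermediate
19 | 3-methylbut-3-en-1-ol | C=C(C)CCO | starting material
20 | tert-butyl[(3-methylbut-3-en-1-yl)oxy]diphenylsilane | C=C(C)CCO[Si](c1ccccc1)(c1ccccc1)C(C)(C)C | intermediate
21 | O-triethylsilyl peroxycarbenium ion at C5 | C[C@@H](CCCCc1ccccc1)CCC[C@@H](C)CC(C)=[O+]O[Si](CC)(CC)CC | intermediate
22 | tertiary C3 carbocation with the C4–C5 bond formed (5S) | C[C@@H](CCCCc1ccccc1)CCC[C@@H](C)C[C@](C)(C[C+](C)CCO[Si](c1ccccc1)(c1ccccc1)C(C)(C)C)OO[Si](CC)(CC)CC | intermediate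
23 | tert-butyl(2-{(3S,5R)-5-[(2R,6S)-2,6-dimethyl-10-phenyldecyl]-3,5-dimethyl-1,2-dioxolan-3-yl}ethoxy)diphenylsilane | C[C@@H](CCCCc1ccccc1)CCC[C@@H](C)C[C@]1(C)C[C@](C)(CCO[Si](c2ccccc2)(c2ccccc2)C(C)(C)C)OO1 | intermediate
24 | 2-{(3S,5R)-5-[(2R,6S)-2,6-dimethyl-10-phenyldecyl]-3,5-dimethyl-1,2-dioxolan-3-yl}ethan-1-ol | C[C@@H](CCCCc1ccccc1)CCC[C@@H](C)C[C@]1(C)C[C@](C)(CCO)OO1 | intermediate
25 | 2-{(3R,5R)-5-[(2R,6S)-2,6-dimethyl-10-phenyldecyl]-3,5-dimethyl-1,2-dioxolan-3-yl}acetaldehyde | C[C@@H](CCCCc1ccccc1)CCC[C@@H](C)C[C@]1(C)C[C@](C)(CC=O)OO1 | intermediate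
26 | 2-{(3R,5R)-5-[(2R,6S)-2,6-dimethyl-10-phenyldecyl]-3,5-dimethyl-1,2-dioxolan-3-yl}acetic acid | C[C@@H](CCCCc1ccccc1)CCC[C@@H](C)C[C@]1(C)C[C@](C)(CC(=O)O)OO1 | target

## Step count and risks

Total step count: 13.
Longest linear sequence: 9 (steps 1–3, 7–9, 11–13; the branch through steps 4–6 is equally long).

**Step 11.** Several processes may compete.
- Cation 22 may lose a proton or pick up chloride before O2 closes the ring.
- Ion 21 may fragment by migration of a carbon substituent to oxygen.
- Weak face selection at C5, combined with only a modest cis preference, spreads the material over four diastereomers that have to be separated in one operation.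

The fallback sets out from 18 and 19 and returns at 23. It forms the same two bonds in separate operations.
- Compound 19 is doubly lithiated (n-BuLi, TMEDA) and silylated with Me3SiCl to give trimethyl({3-[(trimethylsilyl)methyl]but-3-en-1-yl}oxy)silane F1.
- Dilute acid removes the O-silyl group to give 3-[(trimethylsilyl)methyl]but-3-en-1-ol F2.
- TBDPSCl/imidazole then gives the allylsilane silyl ether F3.
- Hosomi–Sakurai-type allylation of the peroxycarbenium ion from 18 (SnCl4, CH2Cl2, −78 °C) forms C4–C5. Loss of Me3Si ends the cationic stage cleanly and gives the homoallylic triethylsilyl peroxide F4, whose C5 epimers form only a two-component mixture to separate.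
- AcOH/THF/H2O frees the homoallylic hydroperoxide F5.
- 5-exo cycloperoxymercuration with Hg(OAc)2 forms C3–O2 and gives the acetoxymercuriomethyl dioxolane F6. Its C3 epimers are again a two-component mixture.
- NaBH4/aq NaOH replaces mercury by hydrogen to give 23.

**Step 8.** Three processes may reduce the return of 17.
- The primary ozonide may cleave in the unwanted direction, to ketone plus formaldehyde oxide.
- Excess ozone may erode the phenyl ring.
- The hydroperoxy ketal may revert to the ketone on silica.

The fallback sets out from 15 and returns at 17. Ozonolysis with reductive work-up (O3, CH2Cl2, −78 °C; PPh3) gives (4R,8S)-4,8-dimethyl-12-phenyldodecan-2-one F7. This ketone is also what the unwanted cleavage direction in step 8 would leave, so that material can be recycled. Iodine-catalysed perhydrolysis of this acyclic ketone (30% H2O2, I2 10 mol %, MeOH, rt) then builds the methoxy hydroperoxide 17 from the carbonyl side.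

**Step 7.** Grignard formation may be accompanied by Wurtz-type homocoupling. Displacement at the β-branched tosylate may also be slow enough for reduction, elimination or halide exchange to compete.

The fallback sets out from 7 and 13 and returns at 15. It replaces the organometallic coupling by a sulfone union.
- Compound 7 with PhSO2Na (DMF, 60 °C) gives {[(3S)-3-methyl-7-phenylheptyl]sulfonyl}benzene F8.
- Compound 13 with NaI (acetone, reflux) gives (4S)-5-iodo-2,4-dimethylpent-1-ene F9.
- Lithiation of F8 (n-BuLi, THF–DMPU, −78 °C) and alkylation with F9 form C8–C9 in the C9-phenylsulfonyl derivative of 15, F10 (epimers at C9).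
- Reductive desulfonylation (Na/Hg, Na2HPO4, MeOH) should spare the 1,1-disubstituted alkene and the arene and deliver 15.

## Further compounds

F1 | step 11 | trimethyl({3-[(trimethylsilyl)methyl]but-3-en-1-yl}oxy)silane | C=C(CCO[Si](C)(C)C)C[Si](C)(C)C
F2 | step 11 | 3-[(trimethylsilyl)methyl]but-3-en-1-ol | C=C(CCO)C[Si](C)(C)C
F3 | step 11 | tert-butyldiphenyl({3-[(trimethylsilyl)methyl]but-3-en-1-yl}oxy)silane | C=C(CCO[Si](c1ccccc1)(c1ccccc1)C(C)(C)C)C[Si](C)(C)C
F4 | step 11 | homoallylic triethylsilyl peroxide (5R, C3 as exocyclic methylene) | C[C@@H](CCCCc1ccccc1)CCC[C@@H](C)C[C@](C)(CC(=C)CCO[Si](c1ccccc1)(c1ccccc1)C(C)(C)C)OO[Si](CC)(CC)CC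
F5 | step 11 | homoallylic hydroperoxide (5R) | C[C@@H](CCCCc1ccccc1)CCC[C@@H](C)C[C@](C)(CC(=C)CCO[Si](c1ccccc1)(c1ccccc1)C(C)(C)C)OO
F6 | step 11 | cis-dioxolane with CH2HgOAc in place of the C3 methyl group | C[C@@H](CCCCc1ccccc1)CCC[C@@H](C)C[C@]1(C)C[C@](C[Hg]OC(C)=O)(CCO[Si](c2ccccc2)(c2ccccc2)C(C)(C)C)OO1
F7 | step 8 | (4R,8S)-4,8-dimethyl-12-phenyldodecan-2-one | C[C@@H](CCCCc1ccccc1)CCC[C@@H](C)CC(C)=O
F8 | step 7 | {[(3S)-3-methyl-7-phenylheptyl]sulfonyl}benzene | C[C@@H](CCCCc1ccccc1)CCS(=O)(=O)c1ccccc1
F9 | step 7 | (4S)-5-iodo-2,4-dimethylpent-1-ene | C=C(C)C[C@H](C)CI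
F10 | step 7 | C9-phenylsulfonyl derivative of 15 (epimers at C9) | C[C@@H](CCCCc1ccccc1)CC(C[C@@H](C)CC(C)=C)S(=O)(=O)c1ccccc1
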